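The runs come from a simulation on assumed constants; noise was put on by code.

Two questions stand on the blue flask, which is still running: how much target, all its forms counted, there is at 4.0 min, and how near saturation c(dissolved substrate) stands then.

the same everywhere: solid substrate 0.25 M
- blue: reagent 0.50 M; the very flask that is asked about, followed so far
- grey: reagent 0.34 M; run made earlier
- flask: reagent 0.500 M; time 4.0 min

blue run (percent of the solid substrate charged)

| time / s | target / % | solid product / % |
|---|---|---|
| 25.0 | 7 | 0 |
| 50.0 | 16 | 0 |
| 80.0 | 18 | 1 |
| 90.0 | 25 | 3 |
| 120 | 33 | 0 |

grey run (percent of the solid substrate charged)

| time / min | target / % | solid product / % |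
|---|---|---|
| 0.333 | 1 | 0 |
| 1.00 | 14 | 0 |
| 2.00 | 29 | 2 |
| 3.00 | 48 | 0 |
| 4.00 | 59 | 12 |

(standard deviation of a reading: 1.5 percentage points)

1. how much target and solid product and idle adduct together there is at 4.0 min, in percent of the solid substrate charged
2. concentration of dissolved substrate in solution at 4.0 min, in percent of saturation

- for target the solid product and idle adduct are counted in
- as a solid, counted per litre of solution: solid substrate, solid product
- the analysis behind the earlier runs scatters by 1.5 percentage points, standard deviation
- at the start none of the solid substrate is in solution
- dissolved substrate means what is dissolved; the solid is not counted in it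

Two people at the board disagree. The first holds that the solution reaction is slow and sets the pace while the solid keeps the solution full. The pace then goes with c(reagent), whose charges stand in the ratio 1.47, so on this view grey's reading of 59% at 4.00 min scales to 86.8% for blue. The second holds that dissolved substrate reacts as it arrives, which makes dissolution the rate-limiting step and leaves the pace free of c(reagent).

The readings can choose. At 2.00 min grey reads 29%, which the first view scales to 42.6% for blue, but blue reads 33% at 120 s. The ratio of these two readings, 1.14, is smaller than the ratio of the charges, so I side with the second.

The forecast, on that side, gives 69% and 10%, holding that “the rate is set by dissolution, not by the solution reaction”. My own number differs from it. The target column already counts solid product, so grey reads 59%, not 71. Over 4.00 min that reading gives a supply rate of 0.147 min⁻¹, the average share of the charged solid substrate reaching the target column per minute. For blue at 4.0 min I therefore commit to 58.8%, and for saturation to nothing firmer than "well below".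

The blue flask gives 61.3% and 3.68%.

    solid substrate ⇌ dissolved substrate, rate k1*(cs1 - [dissolved substrate]) while solid is left; crystals form when [dissolved substrate] > cs1 (solubility = 0.130 M, k = 0.00597 s⁻¹)
    dissolved substrate + reagent → target (k = 0.512 L mol⁻¹ s⁻¹)
    solid product ⇌ target, rate k3*(cs3 - [target]) while solid is left; crystals form when [target] > cs3 (solubility = 0.110 M, k = 0.360 s⁻¹)
    reagent + target ⇌ idle adduct, settled at all times (K = 0.680 L mol⁻¹)
    target ⇌ isomer of the product (K = 1.06, k = 0.00174 s⁻¹)

The figure from the supply rate lies 2.3 percentage points below the blue flask. In the blue flask the half-life of dissolved substrate by its conversion with reagent alone, at the concentrations as charged, is 2.7 s, far shorter than 4.0 min. On the neighbour charged with 0.30 M of reagent, the same supply rate again gives 58.8%, and that flask holds 56.9%. The first view's c(reagent) has its region in c(dissolved substrate), which at 4.00 min stands at 1.91% of the charge in the blue flask and 4.20% in the neighbour.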